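**Retrosynthetic overview** (cembrane locants: C2 = lactone O–CH, C1 = ring-fusion CH, C11/C12 = oxirane, C13 = CH–OAc, C15/C16/C17 = lactone α-carbon, C=O and exocyclic CH2)
1. The 14-membered ring and the γ-lactone are closed together in the last step: C1–C2 by iridium-catalysed transfer-hydrogenative 2-(alkoxycarbonyl)allylation of the C2 allylic alcohol by the C17 allylic carbonate, then lactonisation.
2. The allylic carbonate/enoate (C1=C15) comes from ruthenium-catalysed cross-metathesis of a terminal alkene with an acrylate carbonate.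
3. C6–C7 comes from a palladium-catalysed B-alkyl Suzuki coupling of an east alkyl iodide (C2–C6) with a west alkenyl iodide (C7–C14 plus C1).
4. West fragment: oxirane by matched Sharpless epoxidation of the C13 carbinol, which is set by Brown allylation of an (E,E)-iododienal (Negishi carboalumination of pent-4-yn-1-ol, then Wittig). East fragment: carboalumination/hydroxymethylation of but-3-yn-1-ol.
5. Ring order: oxirane first (fragment stage), then carbocycle and lactone in one final operation.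

Assumption: in step 18 the (R)-antipode of SEGPHOS is taken as the one that sends the allyl group to the Re face of the C2 aldehyde (needed for 1S,2S); if the first cyclisation shows the opposite sense, (S)-SEGPHOS is used.

**Route**

Step 1
Reactants: 1 bromoethane
Product: 2 ethyltriphenylphosphonium bromide
Conditions: PPh3, toluene, 110 °C (sealed)
Reagents that add atoms: triphenylphosphine c1ccccc1P(c1ccccc1)c1ccccc1
Why: SN2 quaternisation of the phosphine by a primary bromide (phosphonium salt formation).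

Step 2
Reactants: 2 ethyltriphenylphosphonium bromide; 3 ethyl formate
Product: 5 2-(triphenylphosphoranylidene)propanal, via ethylidene ylide 4 (not isolated)
Conditions: KOt-Bu (2 equiv), THF, 0 °C; then HCO2Et, 0 °C to rt
Reagents that add atoms: none
Why: Deprotonation gives the non-stabilised ylide, and its C-formylation with loss of ethanol gives the stabilised formyl ylide (ylide acylation).

Step 3
Reactants: 6 pent-4-yn-1-ol
Product: 8 (4E)-5-iodo-4-methylpent-4-en-1-ol, via alkenylalane 7 (not isolated)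
Conditions: Me3Al (3 equiv), Cp2ZrCl2 (0.25 equiv), CH2Cl2, 0 °C to rt; then I2, THF, −30 °C
Reagents that add atoms: trimethylaluminium C[Al](C)C; iodine II
Why: Negishi zirconium-catalysed carboalumination adds methyl and aluminium syn across the alkyne with aluminium on the terminal carbon, and iodinolysis with retention gives the (E)-iodide.

Step 4
Reactants: 8 (4E)-5-iodo-4-methylpent-4-en-1-ol
Product: 9 (4E)-5-iodo-4-methylpent-4-enal
Conditions: TEMPO (10 mol%), PhI(OAc)2, CH2Cl2, rt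
Reagents that add atoms: none
Why: TEMPO/PhI(OAc)2 oxidation of a primary alcohol stops at the aldehyde and leaves the alkenyl iodide untouched.

Step 5
Reactants: 9 (4E)-5-iodo-4-methylpent-4-enal; 5 2-(triphenylphosphoranylidene)propanal
Product: 10 (2E,6E)-7-iodo-2,6-dimethylhepta-2,6-dienal
Conditions: toluene, 80 °C
Reagents that add atoms: none
Why: Wittig olefination with a stabilised α-methyl formyl ylide gives the (E)-2-methyl enal with high selectivity.

Step 6
Reactants: 10 (2E,6E)-7-iodo-2,6-dimethylhepta-2,6-dienal; 11 allylmagnesium bromide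
Product: 14 (4R,5E,9E)-10-iodo-5,9-dimethyldeca-1,5,9-trien-4-ol, via allylborane 12 (not isolated), via borinate 13 (not isolated)
Conditions: (+)-Ipc2BOMe [from (−)-α-pinene], 11, Et2O, 0 °C to rt; then 10, −78 °C; then NaOH, H2O2, rt
Reagents that add atoms: none
Why: Brown asymmetric allylboration through a closed chair transition state; the (−)-α-pinene-derived reagent attacks the Re face of the enal and so sets the (R)-carbinol (later C13).

Step 7
Reactants: 14 (4R,5E,9E)-10-iodo-5,9-dimethyldeca-1,5,9-trien-4-ol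
Product: 15 (1R)-1-[(2R,3R)-3-[(4E)-5-iodo-4-methylpent-4-en-1-yl]-2-methyloxiran-2-yl]but-3-en-1-ol
Conditions: Ti(OiPr)4 (0.2 equiv), D-(−)-DIPT (0.25 equiv), t-BuOOH (1.5 equiv), 4 Å MS, CH2Cl2, −20 °C
Reagents that add atoms: tert-butyl hydroperoxide CC(C)(C)OO
Why: Sharpless asymmetric epoxidation in the matched sense: D-(−)-tartrate delivers oxygen to the alkene face that the (R)-carbinol itself favours (the fast enantiomer of the kinetic resolution), giving the anti epoxy alcohol (later 11R,12S); only the allylic alkene reacts and the minor (S)-alcohol is left behind.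

Step 8
Reactants: 15 (1R)-1-[(2R,3R)-3-[(4E)-5-iodo-4-methylpent-4-en-1-yl]-2-methyloxiran-2-yl]but-3-en-1-ol
Product: 16 (1R)-1-[(2S,3R)-3-[(4E)-5-iodo-4-methylpent-4-en-1-yl]-2-methyloxiran-2-yl]but-3-en-1-yl acetate
Conditions: Ac2O, Et3N, DMAP (cat.), CH2Cl2, 0 °C
Reagents that add atoms: acetic anhydride CC(=O)OC(C)=O
Why: DMAP-catalysed acylation of the secondary alcohol; no stereocentre is touched (the oxirane C2 descriptor changes from R to S only because the CIP priorities change).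

Step 9
Reactants: 17 but-3-yn-1-ol
Product: 18 1-[(but-3-yn-1-yloxy)methyl]-4-methoxybenzene
Conditions: NaH, PMBCl, Bu4NI (cat.), THF/DMF, 0 °C to rt
Reagents that add atoms: 4-methoxybenzyl chloride COc1ccc(CCl)cc1
Why: Williamson etherification of the alkoxide; the alkyne C–H is not deprotonated under these conditions.

Step 10
Reactants: 18 1-[(but-3-yn-1-yloxy)methyl]-4-methoxybenzene; 19 formaldehyde (as paraformaldehyde)
Product: 22 (2E)-5-[(4-methoxyphenyl)methoxy]-3-methylpent-2-en-1-ol, via alkenylalane 20 (not isolated), via aluminate 21 (not isolated)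
Conditions: Me3Al (2.5 equiv), Cp2ZrCl2 (0.25 equiv), CH2Cl2, rt; then n-BuLi, THF, −78 to 0 °C; then (CH2O)n, rt
Reagents that add atoms: trimethylaluminium C[Al](C)C
Why: Negishi carboalumination (syn, aluminium terminal), then hydroxymethylation of the alkenyl aluminate with retention, gives the (E)-trisubstituted allylic alcohol.

Step 11
Reactants: 22 (2E)-5-[(4-methoxyphenyl)methoxy]-3-methylpent-2-en-1-ol
Product: 23 tert-butyl({(2E)-5-[(4-methoxyphenyl)methoxy]-3-methylpent-2-en-1-yl}oxy)dimethylsilane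
Conditions: TBSCl, imidazole, CH2Cl2, rt
Reagents that add atoms: tert-butyldimethylsilyl chloride CC(C)(C)[Si](C)(C)Cl
Why: Standard silylation of a primary allylic alcohol.

Step 12
Reactants: 23 tert-butyl({(2E)-5-[(4-methoxyphenyl)methoxy]-3-methylpent-2-en-1-yl}oxy)dimethylsilane
Product: 24 (3E)-5-[(tert-butyldimethylsilyl)oxy]-3-methylpent-3-en-1-ol
Conditions: DDQ, CH2Cl2/pH 7 buffer (10:1), 0 °C
Reagents that add atoms: none
Why: Oxidative cleavage of the electron-rich PMB ether by DDQ leaves the silyl ether and the alkene intact.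

Step 13
Reactants: 24 (3E)-5-[(tert-butyldimethylsilyl)oxy]-3-methylpent-3-en-1-ol
Product: 25 tert-butyl{[(2E)-5-iodo-3-methylpent-2-en-1-yl]oxy}dimethylsilane
Conditions: I2, PPh3, imidazole, CH2Cl2, 0 °C
Reagents that add atoms: iodine II
Why: Appel-type (Garegg–Samuelsson) iodination of a primary alcohol by SN2 on the alkoxyphosphonium ion.

Step 14
Reactants: 26 methyl 2-(hydroxymethyl)prop-2-enoate
Product: 27 methyl 2-{[(methoxycarbonyl)oxy]methyl}prop-2-enoate
Conditions: ClCO2Me, pyridine, CH2Cl2, 0 °C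
Reagents that add atoms: methyl chloroformate COC(=O)Cl
Why: Acylation of the primary allylic alcohol to the carbonate, the leaving group used for the iridium step.

Step 15
Reactants: 25 tert-butyl{[(2E)-5-iodo-3-methylpent-2-en-1-yl]oxy}dimethylsilane; 16 (1R)-1-[(2S,3R)-3-[(4E)-5-iodo-4-methylpent-4-en-1-yl]-2-methyloxiran-2-yl]but-3-en-1-yl acetate
Product: 30 (1R)-1-[(2S,3R)-3-[(3E,7E)-9-[(tert-butyldimethylsilyl)oxy]-3,7-dimethylnona-3,7-dien-1-yl]-2-methyloxiran-2-yl]but-3-en-1-yl acetate, via alkyllithium 28 (not isolated), via lithium borinate 29 (not isolated)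
Conditions: 25, t-BuLi (2.1 equiv), Et2O, −78 °C; B-methoxy-9-BBN, THF, −78 °C to rt; then 16, Pd(dppf)Cl2 (5 mol%), AsPh3, K3PO4 (3 M aq), DMF, rt
Reagents that add atoms: none
Why: B-alkyl Suzuki–Miyaura coupling: the borinate transmetallates to the alkenylpalladium iodide formed from 16 and zerovalent palladium, and reductive elimination forms C6–C7 with retention of the (E)-geometry; oxirane, acetate and terminal alkene do not react.

Step 16
Reactants: 30 (1R)-1-[(2S,3R)-3-[(3E,7E)-9-[(tert-butyldimethylsilyl)oxy]-3,7-dimethylnona-3,7-dien-1-yl]-2-methyloxiran-2-yl]but-3-en-1-yl acetate; 27 methyl 2-{[(methoxycarbonyl)oxy]methyl}prop-2-enoate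
Product: 31 methyl (2E,5R)-5-acetoxy-5-[(2S,3R)-3-[(3E,7E)-9-[(tert-butyldimethylsilyl)oxy]-3,7-dimethylnona-3,7-dien-1-yl]-2-methyloxiran-2-yl]-2-{[(methoxycarbonyl)oxy]methyl}pent-2-enoate
Conditions: 27 (5 equiv), second-generation Hoveyda–Grubbs catalyst RuCl2(H2IMes)(=CH-C6H4-2-OiPr) (10 mol%), CH2Cl2, 40 °C
Reagents that add atoms: none
Why: Olefin cross-metathesis of the only terminal alkene with a 1,1-disubstituted acrylate gives the thermodynamically favoured (E)-trisubstituted enoate; the trisubstituted alkenes are spectators.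

Step 17
Reactants: 31 methyl (2E,5R)-5-acetoxy-5-[(2S,3R)-3-[(3E,7E)-9-[(tert-butyldimethylsilyl)oxy]-3,7-dimethylnona-3,7-dien-1-yl]-2-methyloxiran-2-yl]-2-{[(methoxycarbonyl)oxy]methyl}pent-2-enoate
Product: 32 methyl (2E,5R)-5-acetoxy-5-[(2S,3R)-3-[(3E,7E)-9-hydroxy-3,7-dimethylnona-3,7-dien-1-yl]-2-methyloxiran-2-yl]-2-{[(methoxycarbonyl)oxy]methyl}pent-2-enoate
Conditions: Bu4NF, AcOH (1:1), THF, 0 °C to rt
Reagents that add atoms: none
Why: Buffered fluoride cleaves the primary allylic silyl ether without touching oxirane, acetate or carbonate.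

Step 18
Reactants: 32 methyl (2E,5R)-5-acetoxy-5-[(2S,3R)-3-[(3E,7E)-9-hydroxy-3,7-dimethylnona-3,7-dien-1-yl]-2-methyloxiran-2-yl]-2-{[(methoxycarbonyl)oxy]methyl}pent-2-enoate
Product: 35 (1S,2S,3E,7E,11R,12S,13R)-13-acetoxy-11,12-epoxycembra-3,7,15(17)-trien-16,2-olide, via enal 33 (not isolated), via hydroxy ester 34 (not isolated)
Conditions: [Ir(cod)Cl]2 (5 mol%), (R)-SEGPHOS (10 mol%), 4-cyano-3-nitrobenzoic acid (10 mol%), Cs2CO3 (20 mol%), THF, 70 °C, 32 added over 12 h (2 mM final)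
Reagents that add atoms: none
Why: Proposed new method: an intramolecular, catalyst-controlled iridium-catalysed transfer-hydrogenative 2-(alkoxycarbonyl)allylation from the alcohol oxidation level, in which the iridium alkoxide of the C2 allylic alcohol undergoes β-hydride elimination (carbinol C–H cleavage) to enal 33, the iridium hydride is deprotonated to monovalent iridium that ionises the allylic carbonate with loss of CO2, and the (Z)-σ-allyl iridium (C14 anti to the ester) adds to the tethered aldehyde through a closed chair transition state on the Re face set by the ligand to give the syn adduct 34 (1S,2S), which lactonises in situ to the cis-fused α-methylene lactone; closest known reaction type: the intermolecular Krische-type iridium-catalysed 2-(alkoxycarbonyl)allylation of primary alcohols to α-methylene-γ-butyrolactones, together with stoichiometric CrCl2-mediated allylation macrocyclisations.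

**Compound list**

1 | bromoethane | CCBr | starting material
2 | ethyltriphenylphosphonium bromide | CC[P+](c1ccccc1)(c1ccccc1)c1ccccc1.[Br-] | intermediate
3 | ethyl formate | CCOC=O | starting material
4 | ethylidenetriphenylphosphorane | CC=P(c1ccccc1)(c1ccccc1)c1ccccc1 | intermediate
5 | 2-(triphenylphosphoranylidene)propanal | CC(C=O)=P(c1ccccc1)(c1ccccc1)c1ccccc1 | intermediate
6 | pent-4-yn-1-ol | C#CCCCO | starting material
7 | (E)-[5-(dimethylalumanyloxy)-2-methylpent-1-en-1-yl]dimethylalumane | C[Al](C)/C=C(\C)CCCO[Al](C)C | intermediate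
8 | (4E)-5-iodo-4-methylpent-4-en-1-ol | OCCC/C(C)=C/I | intermediate
9 | (4E)-5-iodo-4-methylpent-4-enal | O=CCC/C(C)=C/I | intermediate
10 | (2E,6E)-7-iodo-2,6-dimethylhepta-2,6-dienal | O=C/C(C)=C/CC/C(C)=C/I | intermediate
11 | allylmagnesium bromide | C=CC[Mg]Br | starting material
12 | allylbis[(1S,2R,3S,5S)-2,6,6-trimethylbicyclo[3.1.1]hept-3-yl]borane | C=CCB([C@H]1C[C@H]2C[C@@H]([C@@H]1C)C2(C)C)[C@H]1C[C@H]2C[C@@H]([C@@H]1C)C2(C)C | intermediate
13 | (4R,5E,9E)-10-iodo-5,9-dimethyldeca-1,5,9-trien-4-yl bis[(1S,2R,3S,5S)-2,6,6-trimethylbicyclo[3.1.1]hept-3-yl]borinate | I/C=C(\C)CC/C=C(\C)[C@H](OB([C@H]1C[C@H]2C[C@@H]([C@@H]1C)C2(C)C)[C@H]1C[C@H]2C[C@@H]([C@@H]1C)C2(C)C)CC=C | intermediate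
14 | (4R,5E,9E)-10-iodo-5,9-dimethyldeca-1,5,9-trien-4-ol | I/C=C(\C)CC/C=C(\C)[C@H](O)CC=C | intermediate
15 | (1R)-1-[(2R,3R)-3-[(4E)-5-iodo-4-methylpent-4-en-1-yl]-2-methyloxiran-2-yl]but-3-en-1-ol | I/C=C(\C)CC[C@H]1O[C@]1(C)[C@H](O)CC=C | intermediate
16 | (1R)-1-[(2S,3R)-3-[(4E)-5-iodo-4-methylpent-4-en-1-yl]-2-methyloxiran-2-yl]but-3-en-1-yl acetate | I/C=C(\C)CC[C@H]1O[C@]1(C)[C@H](OC(C)=O)CC=C | intermediate
17 | but-3-yn-1-ol | C#CCCO | starting material
18 | 1-[(but-3-yn-1-yloxy)methyl]-4-methoxybenzene | C#CCCOCc1ccc(OC)cc1 | intermediate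
19 | formaldehyde (as paraformaldehyde) | C=O | starting material
20 | (E)-{4-[(4-methoxyphenyl)methoxy]-2-methylbut-1-en-1-yl}dimethylalumane | C[Al](C)/C=C(\C)CCOCc1ccc(OC)cc1 | intermediate
21 | lithium butyl{(E)-4-[(4-methoxyphenyl)methoxy]-2-methylbut-1-en-1-yl}dimethylaluminate | [Li+].CCCC[Al-](C)(C)/C=C(\C)CCOCc1ccc(OC)cc1 | intermediate
22 | (2E)-5-[(4-methoxyphenyl)methoxy]-3-methylpent-2-en-1-ol | OC/C=C(\C)CCOCc1ccc(OC)cc1 | intermediate
23 | tert-butyl({(2E)-5-[(4-methoxyphenyl)methoxy]-3-methylpent-2-en-1-yl}oxy)dimethylsilane | CC(C)(C)[Si](C)(C)OC/C=C(\C)CCOCc1ccc(OC)cc1 | intermediate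
24 | (3E)-5-[(tert-butyldimethylsilyl)oxy]-3-methylpent-3-en-1-ol | OCC/C(C)=C/CO[Si](C)(C)C(C)(C)C | intermediate
25 | tert-butyl{[(2E)-5-iodo-3-methylpent-2-en-1-yl]oxy}dimethylsilane | ICC/C(C)=C/CO[Si](C)(C)C(C)(C)C | intermediate
26 | methyl 2-(hydroxymethyl)prop-2-enoate | C=C(CO)C(=O)OC | starting material
27 | methyl 2-{[(methoxycarbonyl)oxy]methyl}prop-2-enoate | C=C(COC(=O)OC)C(=O)OC | intermediate
28 | {(3E)-5-[(tert-butyldimethylsilyl)oxy]-3-methylpent-3-en-1-yl}lithium | [Li]CC/C(C)=C/CO[Si](C)(C)C(C)(C)C | intermediate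
29 | lithium 9-{(3E)-5-[(tert-butyldimethylsilyl)oxy]-3-methylpent-3-en-1-yl}-9-methoxy-9-boranuidabicyclo[3.3.1]nonane | [Li+].CO[B-]1(CC/C(C)=C/CO[Si](C)(C)C(C)(C)C)C2CCCC1CCC2 | intermediate
30 | (1R)-1-[(2S,3R)-3-[(3E,7E)-9-[(tert-butyldimethylsilyl)oxy]-3,7-dimethylnona-3,7-dien-1-yl]-2-methyloxiran-2-yl]but-3-en-1-yl acetate | CC(C)(C)[Si](C)(C)OC/C=C(\C)CC/C=C(\C)CC[C@H]1O[C@]1(C)[C@H](OC(C)=O)CC=C | intermediate
31 | methyl (2E,5R)-5-acetoxy-5-[(2S,3R)-3-[(3E,7E)-9-[(tert-butyldimethylsilyl)oxy]-3,7-dimethylnona-3,7-dien-1-yl]-2-methyloxiran-2-yl]-2-{[(methoxycarbonyl)oxy]methyl}pent-2-enoate | CC(C)(C)[Si](C)(C)OC/C=C(\C)CC/C=C(\C)CC[C@H]1O[C@]1(C)[C@H](OC(C)=O)C/C=C(\COC(=O)OC)C(=O)OC | intermediate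
32 | methyl (2E,5R)-5-acetoxy-5-[(2S,3R)-3-[(3E,7E)-9-hydroxy-3,7-dimethylnona-3,7-dien-1-yl]-2-methyloxiran-2-yl]-2-{[(methoxycarbonyl)oxy]methyl}pent-2-enoate | OC/C=C(\C)CC/C=C(\C)CC[C@H]1O[C@]1(C)[C@H](OC(C)=O)C/C=C(\COC(=O)OC)C(=O)OC | intermediate
33 | methyl (2E,5R)-5-acetoxy-5-[(2S,3R)-3-[(3E,7E)-3,7-dimethyl-9-oxonona-3,7-dien-1-yl]-2-methyloxiran-2-yl]-2-{[(methoxycarbonyl)oxy]methyl}pent-2-enoate | O=C/C=C(\C)CC/C=C(\C)CC[C@H]1O[C@]1(C)[C@H](OC(C)=O)C/C=C(\COC(=O)OC)C(=O)OC | intermediate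
34 | methyl 2-[(1S,2S,3E,7E,11R,12S,13R)-13-acetoxy-11,12-epoxy-2-hydroxy-4,8,12-trimethylcyclotetradeca-3,7-dien-1-yl]prop-2-enoate | O[C@H]1/C=C(\C)CC/C=C(\C)CC[C@H]2O[C@]2(C)[C@H](OC(C)=O)C[C@H]1C(=C)C(=O)OC | intermediate
35 | (1S,2S,3E,7E,11R,12S,13R)-13-acetoxy-11,12-epoxycembra-3,7,15(17)-trien-16,2-olide (CNP0146076.4) | C=C1C(=O)O[C@H]2/C=C(\C)CC/C=C(\C)CC[C@H]3O[C@]3(C)[C@H](OC(C)=O)C[C@@H]12 | target

**Step count and risks**

Total: 18 steps. Longest linear sequence: 10 steps (3, 4, 5, 6, 7, 8, 15, 16, 17, 18; the branch 1, 2, 5–8, 15–18 is equally long).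

The three steps most likely to fail:

Step 18, the proposed iridium macrocyclisation. The risks are oligomerisation, slow ionisation of the trisubstituted allylic carbonate and uncertain catalyst control over C1/C2. The fallback is a stoichiometric CrCl2-mediated Nozaki–Hiyama allylation macrocyclisation, which is known chemistry. It sets out from 30. Cross-metathesis with methyl 2-(bromomethyl)prop-2-enoate (same ruthenium catalyst) gives methyl (2Z,5R)-5-acetoxy-2-(bromomethyl)-5-[(2S,3R)-3-[(3E,7E)-9-[(tert-butyldimethylsilyl)oxy]-3,7-dimethylnona-3,7-dien-1-yl]-2-methyloxiran-2-yl]pent-2-enoate F8. HF·pyridine/pyridine in THF gives the allylic alcohol methyl (2Z,5R)-5-acetoxy-2-(bromomethyl)-5-[(2S,3R)-3-[(3E,7E)-9-hydroxy-3,7-dimethylnona-3,7-dien-1-yl]-2-methyloxiran-2-yl]pent-2-enoate F9. MnO2 in CH2Cl2 gives the bromo enal methyl (2Z,5R)-5-acetoxy-2-(bromomethyl)-5-[(2S,3R)-3-[(3E,7E)-3,7-dimethyl-9-oxonona-3,7-dien-1-yl]-2-methyloxiran-2-yl]pent-2-enoate F10. Slow addition of F10 to excess CrCl2 in THF closes the ring through the (Z)-allylchromium chair transition state (syn adduct) to 34, which lactonises and so comes back to the route at 35.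

Step 16, the cross-metathesis with a functionalised 1,1-disubstituted acrylate. The risks are low conversion and E/Z mixtures. The fallback avoids metathesis and builds the enoate by carbonyl chemistry before the fragment union. It sets out from 16. OsO4 (cat.)/NaIO4/2,6-lutidine cleaves the only unhindered alkene to the aldehyde (1R)-1-[(2S,3R)-3-[(4E)-5-iodo-4-methylpent-4-en-1-yl]-2-methyloxiran-2-yl]-3-oxopropyl acetate F3. A base-free Baylis–Hillman surrogate, [1-(methoxycarbonyl)vinyl]diisobutylalane from methyl propiolate, i-Bu2AlH and NMO, adds to give methyl (3RS,5R)-5-acetoxy-3-hydroxy-5-[(2S,3R)-3-[(4E)-5-iodo-4-methylpent-4-en-1-yl]-2-methyloxiran-2-yl]-2-methylidenepentanoate F4. Suzuki coupling with borinate 29 as in step 15 gives methyl (3RS,5R)-5-acetoxy-5-[(2S,3R)-3-[(3E,7E)-9-[(tert-butyldimethylsilyl)oxy]-3,7-dimethylnona-3,7-dien-1-yl]-2-methyloxiran-2-yl]-3-hydroxy-2-methylidenepentanoate F5. Ac2O/DMAP gives the secondary allylic acetate methyl (3RS,5R)-3,5-diacetoxy-5-[(2S,3R)-3-[(3E,7E)-9-[(tert-butyldimethylsilyl)oxy]-3,7-dimethylnona-3,7-dien-1-yl]-2-methyloxiran-2-yl]-2-methylidenepentanoate F6. DABCO in aqueous THF (SN2′–SN2′ transposition) gives the primary alcohol methyl (2E,5R)-5-acetoxy-5-[(2S,3R)-3-[(3E,7E)-9-[(tert-butyldimethylsilyl)oxy]-3,7-dimethylnona-3,7-dien-1-yl]-2-methyloxiran-2-yl]-2-(hydroxymethyl)pent-2-enoate F7. ClCO2Me/pyridine then comes back to the route at 31.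

Step 15, the B-alkyl Suzuki union in the presence of oxirane and acetate. The risks are β-hydride elimination, acetate hydrolysis and oxirane opening. The fallback moves the union ahead of the oxygenation. It sets out from 14. Coupling with borinate 29 under the same palladium conditions gives (4R,5E,9E,13E)-15-[(tert-butyldimethylsilyl)oxy]-5,9,13-trimethylpentadeca-1,5,9,13-tetraen-4-ol F1. Matched Sharpless epoxidation (Ti(OiPr)4, D-(−)-DIPT, t-BuOOH), selective for the allylic alcohol alkene, gives (1R)-1-[(2R,3R)-3-[(3E,7E)-9-[(tert-butyldimethylsilyl)oxy]-3,7-dimethylnona-3,7-dien-1-yl]-2-methyloxiran-2-yl]but-3-en-1-ol F2. Acetylation (Ac2O, DMAP) comes back to the route at 30.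

**Further compounds**

F1 | step 15 | (4R,5E,9E,13E)-15-[(tert-butyldimethylsilyl)oxy]-5,9,13-trimethylpentadeca-1,5,9,13-tetraen-4-ol | CC(C)(C)[Si](C)(C)OC/C=C(\C)CC/C=C(\C)CC/C=C(\C)[C@H](O)CC=C
F2 | step 15 | (1R)-1-[(2R,3R)-3-[(3E,7E)-9-[(tert-butyldimethylsilyl)oxy]-3,7-dimethylnona-3,7-dien-1-yl]-2-methyloxiran-2-yl]but-3-en-1-ol | CC(C)(C)[Si](C)(C)OC/C=C(\C)CC/C=C(\C)CC[C@H]1O[C@]1(C)[C@H](O)CC=C
F3 | step 16 | (1R)-1-[(2S,3R)-3-[(4E)-5-iodo-4-methylpent-4-en-1-yl]-2-methyloxiran-2-yl]-3-oxopropyl acetate | I/C=C(\C)CC[C@H]1O[C@]1(C)[C@H](OC(C)=O)CC=O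
F4 | step 16 | methyl (3RS,5R)-5-acetoxy-3-hydroxy-5-[(2S,3R)-3-[(4E)-5-iodo-4-methylpent-4-en-1-yl]-2-methyloxiran-2-yl]-2-methylidenepentanoate | I/C=C(\C)CC[C@H]1O[C@]1(C)[C@H](OC(C)=O)CC(O)C(=C)C(=O)OC
F5 | step 16 | methyl (3RS,5R)-5-acetoxy-5-[(2S,3R)-3-[(3E,7E)-9-[(tert-butyldimethylsilyl)oxy]-3,7-dimethylnona-3,7-dien-1-yl]-2-methyloxiran-2-yl]-3-hydroxy-2-methylidenepentanoate | CC(C)(C)[Si](C)(C)OC/C=C(\C)CC/C=C(\C)CC[C@H]1O[C@]1(C)[C@H](OC(C)=O)CC(O)C(=C)C(=O)OC
F6 | step 16 | methyl (3RS,5R)-3,5-diacetoxy-5-[(2S,3R)-3-[(3E,7E)-9-[(tert-butyldimethylsilyl)oxy]-3,7-dimethylnona-3,7-dien-1-yl]-2-methyloxiran-2-yl]-2-methylidenepentanoate | CC(C)(C)[Si](C)(C)OC/C=C(\C)CC/C=C(\C)CC[C@H]1O[C@]1(C)[C@H](OC(C)=O)CC(OC(C)=O)C(=C)C(=O)OC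
F7 | step 16 | methyl (2E,5R)-5-acetoxy-5-[(2S,3R)-3-[(3E,7E)-9-[(tert-butyldimethylsilyl)oxy]-3,7-dimethylnona-3,7-dien-1-yl]-2-methyloxiran-2-yl]-2-(hydroxymethyl)pent-2-enoate | CC(C)(C)[Si](C)(C)OC/C=C(\C)CC/C=C(\C)CC[C@H]1O[C@]1(C)[C@H](OC(C)=O)C/C=C(\CO)C(=O)OC
F8 | step 18 | methyl (2Z,5R)-5-acetoxy-2-(bromomethyl)-5-[(2S,3R)-3-[(3E,7E)-9-[(tert-butyldimethylsilyl)oxy]-3,7-dimethylnona-3,7-dien-1-yl]-2-methyloxiran-2-yl]pent-2-enoate | CC(C)(C)[Si](C)(C)OC/C=C(\C)CC/C=C(\C)CC[C@H]1O[C@]1(C)[C@H](OC(C)=O)C/C=C(\CBr)C(=O)OC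
F9 | step 18 | methyl (2Z,5R)-5-acetoxy-2-(bromomethyl)-5-[(2S,3R)-3-[(3E,7E)-9-hydroxy-3,7-dimethylnona-3,7-dien-1-yl]-2-methyloxiran-2-yl]pent-2-enoate | OC/C=C(\C)CC/C=C(\C)CC[C@H]1O[C@]1(C)[C@H](OC(C)=O)C/C=C(\CBr)C(=O)OC
F10 | step 18 | methyl (2Z,5R)-5-acetoxy-2-(bromomethyl)-5-[(2S,3R)-3-[(3E,7E)-3,7-dimethyl-9-oxonona-3,7-dien-1-yl]-2-methyloxiran-2-yl]pent-2-enoate | O=C/C=C(\C)CC/C=C(\C)CC[C@H]1O[C@]1(C)[C@H](OC(C)=O)C/C=C(\CBr)C(=O)OC
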